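The route rests on breaking the O1–C2 bond of the dihydrobenzofuran. Two features are exploited: ring A (the 4-hydroxy-3-methoxyphenyl group) has its hydroxyl para to benzylic C2, so C2 can become the electrophilic end of a p-quinone methide, and ring B carries phenol oxygen O1 ortho to the carbon bearing C3, placed for five-membered closure. One acid-catalysed operation therefore forms O1–C2, closes the furan ring and sets C2 trans to C3 by equilibration. The precursor is an open-chain 1-(ring A)-2-(ring B)propane-1,3-diol with free phenols, a TBDPS ether on C9 and only the future C3 defined, which an Evans aldol sets directly.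

Key step: step 10

Remark (assumption): atom labels follow the dihydrobenzofuran (O1, C2, C3, C3a); in open-chain compounds C7, C8 and C9 are the carbons that become C2, C3 and the CH2O carbon on C3. Because C7 is flattened in the key step, the precursor is carried as the syn (1R,2S) isomer that the aldol delivers, so C3 does not depend on a relay from the carbinol centre.

Step 1
Reactants: 1 dihydroconiferyl alcohol [4-(3-hydroxypropyl)-2-methoxyphenol]
Product: 2 2-bromo-4-(3-hydroxypropyl)-6-methoxyphenol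
Conditions: NBS (1.0 equiv), iPr2NH (10 mol %), CH2Cl2, 0 °C
Reagents that add atoms: N-bromosuccinimide, O=C1CCC(=O)N1Br
Why: Amine-catalysed electrophilic aromatic bromination of a phenol: with the para position taken by the side chain, the free hydroxyl steers bromine to its one open ortho carbon (the future C3a), which is why bromination precedes capping of the phenol.

Step 2
Reactants: 2 2-bromo-4-(3-hydroxypropyl)-6-methoxyphenol
Product: 3 2-(benzyloxy)-1-bromo-5-[3-(benzyloxy)propyl]-3-methoxybenzene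
Conditions: NaH (2.5 equiv), BnBr (2.4 equiv), Bu4NI (cat.), DMF, 0 °C to rt
Reagents that add atoms: benzyl bromide, BrCc1ccccc1
Why: Double Williamson ether synthesis: NaH forms the phenolate and the primary alkoxide, and both are benzylated by SN2 attack on BnBr while the aryl bromide is inert.

Step 3
Reactants: 3 2-(benzyloxy)-1-bromo-5-[3-(benzyloxy)propyl]-3-methoxybenzene
Product: 4 ethyl 2-{2-(benzyloxy)-5-[3-(benzyloxy)propyl]-3-methoxyphenyl}acetate
Conditions: BrZnCH2CO2Et (1.5 equiv; from BrCH2CO2Et, Zn dust, TMSCl cat., THF, 40 °C), Pd(dba)2 (2 mol %), XPhos (4 mol %), THF, 65 °C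
Reagents that add atoms: ethyl bromoacetate, CCOC(=O)CBr (used as its zinc reagent 2-ethoxy-2-oxoethylzinc bromide, CCOC(=O)C[Zn]Br)
Why: Negishi-type cross-coupling of a Reformatsky reagent (Pd-catalysed α-arylation of a zinc ester enolate): zerovalent palladium with the bulky XPhos ligand inserts into the hindered, electron-rich C–Br bond, and the weakly basic zinc enolate transfers the CH2CO2Et group without touching the benzyl ethers.

Step 4
Reactants: 4 ethyl 2-{2-(benzyloxy)-5-[3-(benzyloxy)propyl]-3-methoxyphenyl}acetate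
Product: 5 2-{2-(benzyloxy)-5-[3-(benzyloxy)propyl]-3-methoxyphenyl}acetic acid
Conditions: LiOH·H2O (3 equiv), THF/MeOH/H2O, rt; then 1 M HCl
Reagents that add atoms: lithium hydroxide, [Li+].[OH-]
Why: Saponification of an unhindered ethyl ester, to which both benzyl ethers are inert; acidification frees the arylacetic acid.

Step 5
Reactants: 5 2-{2-(benzyloxy)-5-[3-(benzyloxy)propyl]-3-methoxyphenyl}acetic acid; 6 (R)-4-benzyl-1,3-oxazolidin-2-one
Product: 8 (R)-4-benzyl-3-(2-{2-(benzyloxy)-5-[3-(benzyloxy)propyl]-3-methoxyphenyl}acetyl)-1,3-oxazolidin-2-one, via mixed pivalic anhydride 7 (not isolated)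
Conditions: PivCl (1.1 equiv), Et3N (2.5 equiv), THF, −20 °C; then 6, LiCl, −20 °C to rt
Reagents that add atoms: none
Why: N-Acylation of an Evans oxazolidinone through a mixed pivalic anhydride: LiCl and Et3N make the oxazolidinone nucleophilic enough to attack the less hindered arylacetyl carbonyl, so that no strong base meets the acidic benzylic CH2 group.

Step 6
Reactants: 8 (R)-4-benzyl-3-(2-{2-(benzyloxy)-5-[3-(benzyloxy)propyl]-3-methoxyphenyl}acetyl)-1,3-oxazolidin-2-one; 9 4-(benzyloxy)-3-methoxybenzaldehyde (O-benzylvanillin)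
Product: 12 (R)-4-benzyl-3-[(2R,3R)-2-{2-(benzyloxy)-5-[3-(benzyloxy)propyl]-3-methoxyphenyl}-3-[4-(benzyloxy)-3-methoxyphenyl]-3-hydroxypropanoyl]-1,3-oxazolidin-2-one, via dibutylboron Z-enolate 10 (not isolated), via dibutylboron aldolate 11 (not isolated)
Conditions: Bu2BOTf (1.2 equiv), iPr2NEt (1.4 equiv), CH2Cl2, 0 °C; then 9, −78 to 0 °C; then pH 7 buffer, MeOH, H2O2, 0 °C
Reagents that add atoms: none
Why: Evans syn-aldol reaction: soft enolisation gives the Z boron enolate, which adds to the aldehyde through a chair Zimmerman–Traxler transition state on the enolate face turned away from the benzyl group of the (R)-auxiliary, so that C8 is set by the auxiliary (2R in the imide, S once C9 is reduced) and C7 follows as its syn partner (R), a centre that is later erased.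

Step 7
Reactants: 12 (R)-4-benzyl-3-[(2R,3R)-2-{2-(benzyloxy)-5-[3-(benzyloxy)propyl]-3-methoxyphenyl}-3-[4-(benzyloxy)-3-methoxyphenyl]-3-hydroxypropanoyl]-1,3-oxazolidin-2-one
Product: 13 (1R,2S)-2-{2-(benzyloxy)-5-[3-(benzyloxy)propyl]-3-methoxyphenyl}-1-[4-(benzyloxy)-3-methoxyphenyl]propane-1,3-diol
Conditions: LiBH4 (2.5 equiv), MeOH (2.5 equiv), THF, 0 °C
Reagents that add atoms: none
Why: Reductive cleavage of the N-acyl oxazolidinone: hydride from LiBH4 adds to the lithium-activated exocyclic carbonyl and the aldehyde set free is reduced further to the C9 alcohol at 0 °C, conditions under which retro-aldol cleavage and epimerisation at C8 should not occur, and the auxiliary can be recovered.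

Step 8
Reactants: 13 (1R,2S)-2-{2-(benzyloxy)-5-[3-(benzyloxy)propyl]-3-methoxyphenyl}-1-[4-(benzyloxy)-3-methoxyphenyl]propane-1,3-diol
Product: 14 (1R,2S)-2-{2-(benzyloxy)-5-[3-(benzyloxy)propyl]-3-methoxyphenyl}-1-[4-(benzyloxy)-3-methoxyphenyl]-3-[(tert-butyldiphenylsilyl)oxy]propan-1-ol
Conditions: TBDPSCl (1.05 equiv), imidazole (2 equiv), CH2Cl2, 0 °C to rt
Reagents that add atoms: tert-butyl(chloro)diphenylsilane, CC(C)(C)[Si](Cl)(c1ccccc1)c1ccccc1
Why: Selective silyl ether formation: the bulky TBDPSCl reacts with the primary C9 hydroxyl far faster than with the hindered secondary benzylic C7 hydroxyl, which marks C9 off from the chain alcohol for the later esterification.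

Step 9
Reactants: 14 (1R,2S)-2-{2-(benzyloxy)-5-[3-(benzyloxy)propyl]-3-methoxyphenyl}-1-[4-(benzyloxy)-3-methoxyphenyl]-3-[(tert-butyldiphenylsilyl)oxy]propan-1-ol
Product: 15 (1R,2S)-3-[(tert-butyldiphenylsilyl)oxy]-1-(4-hydroxy-3-methoxyphenyl)-2-[2-hydroxy-5-(3-hydroxypropyl)-3-methoxyphenyl]propan-1-ol
Conditions: H2 (1 atm), Pd/C (10 wt %), EtOAc/EtOH, rt
Reagents that add atoms: none
Why: Catalytic hydrogenolysis of the two aryl benzyl ethers and the alkyl benzyl ether over Pd/C in a neutral medium, in which the silyl ether is stable and the benzylic C7 hydroxyl is expected to survive at room temperature and atmospheric pressure.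

Step 10
Reactants: 15 (1R,2S)-3-[(tert-butyldiphenylsilyl)oxy]-1-(4-hydroxy-3-methoxyphenyl)-2-[2-hydroxy-5-(3-hydroxypropyl)-3-methoxyphenyl]propan-1-ol
Product: 17 3-[(2R,3S)-3-{[(tert-butyldiphenylsilyl)oxy]methyl}-2-(4-hydroxy-3-methoxyphenyl)-7-methoxy-2,3-dihydro-1-benzofuran-5-yl]propan-1-ol, via ring A p-quinone methide 16 (not isolated)
Conditions: TsOH·H2O (10 mol %), CH2Cl2 (0.02 M), rt
Reagents that add atoms: none
Why: TsOH protonates the C7 hydroxyl of 15 and water leaves with help from the para oxygen of ring A, giving the neutral p-quinone methide 16 in which C7 is planar; the ring B phenol oxygen then adds to C7 in a 1,6-conjugate (vinylogous oxa-Michael) addition that restores the aromaticity of ring A and forms the O1–C2 bond. The closest known reaction type is the acid-mediated cyclodehydration of 1-aryl-2-(2-hydroxyaryl)propane-1,3-diols to trans-2-aryl-2,3-dihydrobenzofurans by way of p-quinone methides. The one ring formed, the dihydrofuran, closes in a 5-exo-trig mode, the exocyclic C7=C1 bond of the quinone methide lying outside the new ring. The new stereocentre C2 is controlled by the existing C3 centre: ring closure is reversible under the acid, so the material should settle on the trans isomer, in which the C2 aryl group and the C3 silyloxymethyl group sit on opposite faces, whichever C7 epimer is used. The step needs the phenol oxygen to win over the two aliphatic oxygens and needs trans selectivity; the first is secured by the silyl cap on the C9 oxygen, by the strain of any ring through that oxygen and by the reversibility of capture by the chain alcohol at high dilution, the second by thermodynamic control from the C3 centre set in step 6.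

Step 11
Reactants: 17 3-[(2R,3S)-3-{[(tert-butyldiphenylsilyl)oxy]methyl}-2-(4-hydroxy-3-methoxyphenyl)-7-methoxy-2,3-dihydro-1-benzofuran-5-yl]propan-1-ol; 18 (E)-ferulic acid
Product: 19 3-[(2R,3S)-3-{[(tert-butyldiphenylsilyl)oxy]methyl}-2-(4-hydroxy-3-methoxyphenyl)-7-methoxy-2,3-dihydro-1-benzofuran-5-yl]propyl (E)-3-(4-hydroxy-3-methoxyphenyl)prop-2-enoate
Conditions: PPh3 (1.3 equiv), DIAD (1.3 equiv), THF, 0 °C to rt
Reagents that add atoms: none
Why: Mitsunobu esterification: the chain alcohol, the only aliphatic hydroxyl left free, is activated as an alkoxyphosphonium ion and displaced by the ferulate carboxylate, which forms in preference to the far less acidic phenolates, so neither phenol needs protection and no stereocentre is touched.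

Step 12
Reactants: 19 3-[(2R,3S)-3-{[(tert-butyldiphenylsilyl)oxy]methyl}-2-(4-hydroxy-3-methoxyphenyl)-7-methoxy-2,3-dihydro-1-benzofuran-5-yl]propyl (E)-3-(4-hydroxy-3-methoxyphenyl)prop-2-enoate
Product: 20 3-[(2R,3S)-3-(hydroxymethyl)-2-(4-hydroxy-3-methoxyphenyl)-7-methoxy-2,3-dihydro-1-benzofuran-5-yl]propyl (E)-3-(4-hydroxy-3-methoxyphenyl)prop-2-enoate (CNP0149450.1)
Conditions: TBAF (3 equiv), AcOH (3 equiv), THF, 0 °C to rt
Reagents that add atoms: none
Why: Fluoride-induced cleavage of the silyl ether, driven by the strength of the Si–F bond; buffering with AcOH keeps the medium from becoming basic, so the cinnamate ester, the phenols and the p-hydroxybenzyl aryl ether linkage of the ring are left alone.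

Compound list

1 | dihydroconiferyl alcohol [4-(3-hydroxypropyl)-2-methoxyphenol] | OCCCc1ccc(O)c(OC)c1 | starting material
2 | 2-bromo-4-(3-hydroxypropyl)-6-methoxyphenol | OCCCc1cc(Br)c(O)c(OC)c1 | intermediate
3 | 2-(benzyloxy)-1-bromo-5-[3-(benzyloxy)propyl]-3-methoxybenzene | COc1cc(CCCOCc2ccccc2)cc(Br)c1OCc1ccccc1 | intermediate
4 | ethyl 2-{2-(benzyloxy)-5-[3-(benzyloxy)propyl]-3-methoxyphenyl}acetate | CCOC(=O)Cc1cc(CCCOCc2ccccc2)cc(OC)c1OCc1ccccc1 | intermediate
5 | 2-{2-(benzyloxy)-5-[3-(benzyloxy)propyl]-3-methoxyphenyl}acetic acid | OC(=O)Cc1cc(CCCOCc2ccccc2)cc(OC)c1OCc1ccccc1 | intermediate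
6 | (R)-4-benzyl-1,3-oxazolidin-2-one | O=C1OC[C@@H](Cc2ccccc2)N1 | starting material
7 | mixed anhydride of 5 with pivalic acid (formed in the flask, not isolated) | CC(C)(C)C(=O)OC(=O)Cc1cc(CCCOCc2ccccc2)cc(OC)c1OCc1ccccc1 | intermediate
8 | (R)-4-benzyl-3-(2-{2-(benzyloxy)-5-[3-(benzyloxy)propyl]-3-methoxyphenyl}acetyl)-1,3-oxazolidin-2-one | O=C(Cc1cc(CCCOCc2ccccc2)cc(OC)c1OCc1ccccc1)N1[C@H](Cc2ccccc2)COC1=O | intermediate
9 | 4-(benzyloxy)-3-methoxybenzaldehyde (O-benzylvanillin) | O=Cc1ccc(OCc2ccccc2)c(OC)c1 | starting material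
10 | dibutylboron (Z)-enolate of 8, boron on the enolate oxygen, aryl group cis to that oxygen (formed in the flask, not isolated) | CCCCB(CCCC)O/C(=C\c1cc(CCCOCc2ccccc2)cc(OC)c1OCc1ccccc1)N1[C@H](Cc2ccccc2)COC1=O | intermediate
11 | dibutylboron aldolate of 12, boron on the C7 oxygen (formed in the flask, not isolated) | O=C(N1[C@H](Cc2ccccc2)COC1=O)[C@H](c1cc(CCCOCc2ccccc2)cc(OC)c1OCc1ccccc1)[C@@H](OB(CCCC)CCCC)c1ccc(OCc2ccccc2)c(OC)c1 | intermediate
12 | (R)-4-benzyl-3-[(2R,3R)-2-{2-(benzyloxy)-5-[3-(benzyloxy)propyl]-3-methoxyphenyl}-3-[4-(benzyloxy)-3-methoxyphenyl]-3-hydroxypropanoyl]-1,3-oxazolidin-2-one (syn aldol) | O=C(N1[C@H](Cc2ccccc2)COC1=O)[C@H](c1cc(CCCOCc2ccccc2)cc(OC)c1OCc1ccccc1)[C@@H](O)c1ccc(OCc2ccccc2)c(OC)c1 | intermediate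
13 | (1R,2S)-2-{2-(benzyloxy)-5-[3-(benzyloxy)propyl]-3-methoxyphenyl}-1-[4-(benzyloxy)-3-methoxyphenyl]propane-1,3-diol | OC[C@H](c1cc(CCCOCc2ccccc2)cc(OC)c1OCc1ccccc1)[C@@H](O)c1ccc(OCc2ccccc2)c(OC)c1 | intermediate
14 | (1R,2S)-2-{2-(benzyloxy)-5-[3-(benzyloxy)propyl]-3-methoxyphenyl}-1-[4-(benzyloxy)-3-methoxyphenyl]-3-[(tert-butyldiphenylsilyl)oxy]propan-1-ol | CC(C)(C)[Si](OC[C@H](c1cc(CCCOCc2ccccc2)cc(OC)c1OCc1ccccc1)[C@@H](O)c1ccc(OCc2ccccc2)c(OC)c1)(c1ccccc1)c1ccccc1 | intermediate
15 | (1R,2S)-3-[(tert-butyldiphenylsilyl)oxy]-1-(4-hydroxy-3-methoxyphenyl)-2-[2-hydroxy-5-(3-hydroxypropyl)-3-methoxyphenyl]propan-1-ol (precursor of the key step) | OCCCc1cc(OC)c(O)c(c1)[C@@H](CO[Si](c2ccccc2)(c2ccccc2)C(C)(C)C)[C@@H](O)c1ccc(O)c(OC)c1 | intermediate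
16 | (S)-4-{3-[(tert-butyldiphenylsilyl)oxy]-2-[2-hydroxy-5-(3-hydroxypropyl)-3-methoxyphenyl]propylidene}-2-methoxycyclohexa-2,5-dien-1-one, the ring A p-quinone methide (formed in the flask, not isolated) | OCCCc1cc(OC)c(O)c(c1)[C@@H](CO[Si](c2ccccc2)(c2ccccc2)C(C)(C)C)C=C1C=CC(=O)C(OC)=C1 | intermediate
17 | 3-[(2R,3S)-3-{[(tert-butyldiphenylsilyl)oxy]methyl}-2-(4-hydroxy-3-methoxyphenyl)-7-methoxy-2,3-dihydro-1-benzofuran-5-yl]propan-1-ol (trans; product of the key step) | OCCCc1cc(OC)c2c(c1)[C@@H](CO[Si](c3ccccc3)(c3ccccc3)C(C)(C)C)[C@H](c1ccc(O)c(OC)c1)O2 | intermediate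
18 | (E)-ferulic acid | COc1cc(/C=C/C(=O)O)ccc1O | starting material
19 | 3-[(2R,3S)-3-{[(tert-butyldiphenylsilyl)oxy]methyl}-2-(4-hydroxy-3-methoxyphenyl)-7-methoxy-2,3-dihydro-1-benzofuran-5-yl]propyl (E)-3-(4-hydroxy-3-methoxyphenyl)prop-2-enoate | COc1cc(/C=C/C(=O)OCCCc2cc(OC)c3c(c2)[C@@H](CO[Si](c4ccccc4)(c4ccccc4)C(C)(C)C)[C@H](c2ccc(O)c(OC)c2)O3)ccc1O | intermediate
20 | 3-[(2R,3S)-3-(hydroxymethyl)-2-(4-hydroxy-3-methoxyphenyl)-7-methoxy-2,3-dihydro-1-benzofuran-5-yl]propyl (E)-3-(4-hydroxy-3-methoxyphenyl)prop-2-enoate (CNP0149450.1) | COc1cc(/C=C/C(=O)OCCCc2cc(OC)c3c(c2)[C@@H](CO)[C@H](c2ccc(O)c(OC)c2)O3)ccc1O | target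

Total step count: 12. Longest linear sequence: 12 steps (1 to 20); 6, 9 and 18 are bought and enter in one step each.

Steps most likely to fail

Step 10. Equilibration may stop short of the trans isomer. The quinone methide may be captured between molecules (by the chain alcohol or by an electron-rich ring) faster than it cyclises. It may tautomerise by loss of the C8 proton, which would erase C3. The acid may also erode the silyl ether. The fallback generates the quinone methide with base instead of acid; it sets out from 15 and comes back at 17. Peracetylation of 15 (Ac2O, pyridine, DMAP cat., CH2Cl2, rt) should give (1R,2S)-1-(4-acetoxy-3-methoxyphenyl)-2-[2-acetoxy-5-(3-acetoxypropyl)-3-methoxyphenyl]-3-[(tert-butyldiphenylsilyl)oxy]propyl acetate F1. LiOH in THF/H2O at 0 °C then cleaves the aryl acetates, and the ring A phenolate expels the benzylic acetate in a 1,6-elimination. The ring B phenolate closes the ring on quinone methide 16, and hydrolysis of the chain acetate leaves 17. Water, the only competing nucleophile, would merely return 15.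

Step 11. A phenol oxygen may be alkylated in place of the carboxylate, or the betaine may be consumed unproductively with the sparingly soluble acid. The fallback separates activation from ester formation; it sets out from 17 and comes back at 19. Appel iodination (I2, PPh3, imidazole, CH2Cl2, 0 °C) should turn the chain alcohol into 4-[(2R,3S)-3-{[(tert-butyldiphenylsilyl)oxy]methyl}-5-(3-iodopropyl)-7-methoxy-2,3-dihydro-1-benzofuran-2-yl]-2-methoxyphenol F2. Ferulic acid 18 with KHCO3 in DMF at 40 °C, a base that deprotonates only the carboxylic acid, then gives 19 by SN2 displacement of iodide.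

Step 9. Once the ring A phenol is free, the benzylic C7–O bond may be hydrogenolysed before the slower alkyl benzyl ether is gone. The fallback masks the carbinol during the reduction; it sets out from 14 and comes back at 17. Silylation (TESOTf, 2,6-lutidine, CH2Cl2, −78 °C) should give the C7 triethylsilyl ether of 14 F3. Hydrogenolysis (H2, Pd/C, EtOAc, rt) then gives the C7 triethylsilyl ether of 15 F4. TsOH·H2O in CH2Cl2 ionises this benzylic silyl ether to the same quinone methide 16, which closes to 17.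

Further compounds

F1 | step 10 | (1R,2S)-1-(4-acetoxy-3-methoxyphenyl)-2-[2-acetoxy-5-(3-acetoxypropyl)-3-methoxyphenyl]-3-[(tert-butyldiphenylsilyl)oxy]propyl acetate | CC(=O)OCCCc1cc(OC)c(OC(C)=O)c(c1)[C@@H](CO[Si](c2ccccc2)(c2ccccc2)C(C)(C)C)[C@@H](OC(C)=O)c1ccc(OC(C)=O)c(OC)c1
F2 | step 11 | 4-[(2R,3S)-3-{[(tert-butyldiphenylsilyl)oxy]methyl}-5-(3-iodopropyl)-7-methoxy-2,3-dihydro-1-benzofuran-2-yl]-2-methoxyphenol | ICCCc1cc(OC)c2c(c1)[C@@H](CO[Si](c3ccccc3)(c3ccccc3)C(C)(C)C)[C@H](c1ccc(O)c(OC)c1)O2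
F3 | step 9 | C7 triethylsilyl ether of 14: tert-butyl{[(2S,3R)-2-{2-(benzyloxy)-5-[3-(benzyloxy)propyl]-3-methoxyphenyl}-3-[4-(benzyloxy)-3-methoxyphenyl]-3-[(triethylsilyl)oxy]propyl]oxy}diphenylsilane | CC(C)(C)[Si](OC[C@H](c1cc(CCCOCc2ccccc2)cc(OC)c1OCc1ccccc1)[C@@H](O[Si](CC)(CC)CC)c1ccc(OCc2ccccc2)c(OC)c1)(c1ccccc1)c1ccccc1
F4 | step 9 | C7 triethylsilyl ether of 15: 4-[(1R,2S)-3-[(tert-butyldiphenylsilyl)oxy]-2-[2-hydroxy-5-(3-hydroxypropyl)-3-methoxyphenyl]-1-[(triethylsilyl)oxy]propyl]-2-methoxyphenol | OCCCc1cc(OC)c(O)c(c1)[C@@H](CO[Si](c2ccccc2)(c2ccccc2)C(C)(C)C)[C@@H](O[Si](CC)(CC)CC)c1ccc(O)c(OC)c1
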